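**Plan**
- Retrosynthesis: the C2–Br bond is cut first, then C3–Br is traced back to a C3 carboxyl group (ipso exchange), then the C3–C3a bond of the pyrrole ring is cut, and last the N1–C2 bond between the aniline nitrogen and a propiolate β-carbon.
- Forward: the benzene ring with its C6 bromine is bought as 5-bromo-2-iodoaniline. N1–C2 is made by conjugate addition, the pyrrole ring is closed at C3–C3a on palladium, and the ester is hydrolysed and replaced by bromine while C2 is brominated in the same flask.
- Enabling feature: C3 of the indole is the nucleophilic carbon of an N-aryl enamine and C3a is the benzene carbon ortho to N1. An ortho-iodo N-aryl enaminoester can therefore be joined C3 to C3a, and the ester that activates the enamine ends up at C3, the position where indoles undergo bromodecarboxylation.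
- Stereochemistry: none has to be set; the Z geometry of the enaminoester is incidental.

Key step: step 2

Assumption: the target is planar and achiral (no stereocentre, no configured double bond), so "single enantiomer" places no demand on the route.

**Step 1**
Reactants: 1 5-bromo-2-iodoaniline; 2 methyl propiolate
Product: 3 methyl (Z)-3-[(5-bromo-2-iodophenyl)amino]prop-2-enoate
Conditions: 2 (1.5 equiv), MeOH, reflux, dark
Reagents that add atoms: none
Why: Aza-Michael (conjugate) addition of the aniline nitrogen to the electron-poor alkyne, with the protic solvent protonating the allenolate, should give the enaminoester without any by-product, the Z isomer being favoured by the intramolecular N–H···O=C hydrogen bond (the geometry does not matter later, since push–pull enamines equilibrate).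

**Step 2**
Reactants: 3 methyl (Z)-3-[(5-bromo-2-iodophenyl)amino]prop-2-enoate
Product: 5 methyl 6-bromo-1H-indole-3-carboxylate, via methyl 6-bromo-3H-indole-3-carboxylate 4 (not isolated)
Conditions: Pd(OAc)2 (5 mol %), n-Bu4NCl (1 equiv), NaHCO3 (2.5 equiv), DMF, 80 °C, Ar
Reagents that add atoms: none
Why: Pd(0) formed in situ inserts into the C–I bond of 3; the arylpalladium(II) iodide is then attacked by the enamine carbon alpha to the ester (C-palladation, HI taken up by bicarbonate) to give a six-membered azapalladacycle, and reductive elimination forms C3–C3a and releases 3H-indole 4, which tautomerises to aromatic 5. The closest known reaction type is the palladium-catalysed cyclisation of N-(2-haloaryl) enaminones and enaminoesters to 3-acylindoles and indole-3-carboxylates, an intramolecular Heck-type enamine arylation. The pyrrole ring closes in a formal 5-endo-trig sense, which is feasible because the bond is made by reductive elimination from the six-membered palladacycle and not by a strained 5-endo carbopalladation. No stereocentre survives: the C3 stereocentre of transient 4 is erased on tautomerisation, and the Z/E geometry of 3 is irrelevant because push–pull enamines isomerise under the conditions. Two selectivities are needed: the site of ring closure is fixed by the iodine, which sits para to the bromine and so places that bromine at C6 only, and insertion into C–I in the presence of C–Br is secured by the much faster oxidative addition of aryl iodides to ligand-free palladium at 80 °C, helped by the intramolecular enamine trapping the aryl–Pd species at once.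

**Step 3**
Reactants: 5 methyl 6-bromo-1H-indole-3-carboxylate
Product: 7 6-bromo-1H-indole-3-carboxylic acid, via sodium 6-bromo-1H-indole-3-carboxylate 6 (not isolated)
Conditions: 2 M aq NaOH (5 equiv), MeOH–THF, 65 °C; then 1 M HCl, 0 °C, to pH 3
Reagents that add atoms: sodium hydroxide, [Na+].[OH-]
Why: Saponification (BAc2 ester hydrolysis): the vinylogous carbamate ester is sluggish and is therefore heated with excess hydroxide to give sodium salt 6, the aryl bromide is inert to aqueous base, and cold acidification to pH 3 should liberate acid 7 without the protodecarboxylation that hot acid would cause.

**Step 4**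
Reactants: 7 6-bromo-1H-indole-3-carboxylic acid
Product: 9 2,3,6-tribromo-1H-indole, via 3,6-dibromo-1H-indole 8 (not isolated)
Conditions: NBS (2.05 equiv, two portions), dry DMF, 0 °C to rt, dark, Ar; aq Na2S2O3 work-up, product kept cold and dark
Reagents that add atoms: N-bromosuccinimide, O=C1CCC(=O)N1Br
Why: Electrophilic ipso-substitution (bromodecarboxylation, a Hunsdiecker-type halodecarboxylation of an electron-rich heteroaryl acid): Br+ attacks C3, the most nucleophilic indole position, and the σ-adduct rearomatises by losing CO2 to give 8, whose only remaining pyrrole C–H (C2) then undergoes ordinary electrophilic aromatic bromination, while the bromine-deactivated benzene ring should stay untouched at 0 °C.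

**Compound list**
1 | 5-bromo-2-iodoaniline | Nc1cc(Br)ccc1I | starting material
2 | methyl propiolate (methyl prop-2-ynoate) | C#CC(=O)OC | starting material
3 | methyl (Z)-3-[(5-bromo-2-iodophenyl)amino]prop-2-enoate | COC(=O)/C=C\Nc1cc(Br)ccc1I | intermediate
4 | methyl 6-bromo-3H-indole-3-carboxylate (racemic; not isolated) | COC(=O)C1C=Nc2cc(Br)ccc12 | intermediate
5 | methyl 6-bromo-1H-indole-3-carboxylate | COC(=O)c1c[nH]c2cc(Br)ccc12 | intermediate
6 | sodium 6-bromo-1H-indole-3-carboxylate (not isolated) | [Na+].[O-]C(=O)c1c[nH]c2cc(Br)ccc12 | intermediate
7 | 6-bromo-1H-indole-3-carboxylic acid | OC(=O)c1c[nH]c2cc(Br)ccc12 | intermediate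
8 | 3,6-dibromo-1H-indole (not isolated) | Brc1c[nH]c2cc(Br)ccc12 | intermediate
9 | 2,3,6-tribromo-1H-indole | Brc1ccc2c(Br)c(Br)[nH]c2c1 | target

**Step count**
Total steps: 4. Longest linear sequence: 4 steps (from 1).

**Steps most likely to fail**

Step 4. The risk is over-oxidation. Once C3 carries bromine, the N-unsubstituted indole can be attacked again at C3 and intercepted by traces of water (oxindole formation), brominated further on the benzene ring, or degraded during work-up. Fallback, setting out from 7 and returning at 9: the C2 bromine is introduced by directed lithiation on an N-protected indole, not by a second electrophilic substitution. Acid 7 would be treated with only one equivalent of NBS in DMF at 0 °C to give 8. The crude, unstored 8 would be sulfonylated at once (PhSO2Cl, Bu4NHSO4, 50 % aq NaOH, CH2Cl2) to 3,6-dibromo-1-(phenylsulfonyl)-1H-indole F1. Deprotonation at C2 with LDA in THF at −78 °C and quenching with 1,2-dibromo-1,1,2,2-tetrachloroethane should give 2,3,6-tribromo-1-(phenylsulfonyl)-1H-indole F2. Removal of the sulfonyl group with TBAF in refluxing THF then leads to 9.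

Step 2. The risk is loss of the aryl–palladium intermediate by hydrodeiodination or precipitation of palladium black before the slow C-palladation of the deactivated enamine. If the temperature is raised to compensate, insertion into C–Br with oligomerisation becomes possible. Fallback, setting out from 1 and returning at 8: the pyrrole ring is closed at N1–C2 by alkyne hydroamination, and the carboxyl placeholder is dropped in favour of the innate C3 selectivity of indole bromination. Sonogashira coupling of 1 with ethynyltrimethylsilane at the iodide (PdCl2(PPh3)2, CuI, Et3N, rt) should give 5-bromo-2-[(trimethylsilyl)ethynyl]aniline F3. KOt-Bu in NMP at rt removes silicon and induces 5-endo-dig cyclisation to 6-bromo-1H-indole F4. One equivalent of NBS in DMF at 0 °C then brominates C3 to give 8, which the second equivalent carries on to 9 as in step 4.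

Step 1. The risk is a slow, incomplete addition, because the nitrogen is hindered by the ortho iodine and electronically deactivated; forcing the reaction invites polymerisation of the propiolate. Fallback, setting out from 1 and returning at 3: acid-catalysed addition–elimination replaces the conjugate addition. Aniline 1 would be heated with methyl (E)-3-methoxyacrylate and catalytic TsOH in toluene at 90 °C with removal of methanol, which should give 3 directly. No new compound arises on this detour (F0).

**Further compounds**
F1 | step 4 | 3,6-dibromo-1-(phenylsulfonyl)-1H-indole | Brc1cn(S(=O)(=O)c2ccccc2)c2cc(Br)ccc12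
F2 | step 4 | 2,3,6-tribromo-1-(phenylsulfonyl)-1H-indole | Brc1c(Br)n(S(=O)(=O)c2ccccc2)c2cc(Br)ccc12
F3 | step 2 | 5-bromo-2-[(trimethylsilyl)ethynyl]aniline | C[Si](C)(C)C#Cc1ccc(Br)cc1N
F4 | step 2 | 6-bromo-1H-indole | Brc1ccc2cc[nH]c2c1
F0 | step 1 | none | none
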